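**Remarks on the chemistry (assumptions)**

- Both lactones of the target are (3R,4R). In each, the two benzylic carbons are trans and the C3 hydroxyl is cis to the C4 benzyl group. The configurations of 8, 27 and 30 were re-derived from the target and are mutually consistent, so no structural correction was needed. The acceptor must be the (5S) acetal of (+)-menthol, and 30 is (3R,4S,5S) at lactone 1.
- 5-Bromovanillin (9), 4-benzyloxy-3-methoxybenzaldehyde (17) and 4-benzyloxy-3-methoxybenzyl alcohol (19) are taken as purchasable vanillin derivatives.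

## Structural features

The target is an unsymmetrical dimer of two 3-hydroxy-3,4-dibenzyl-γ-butyrolactones with four guaiacyl-type rings A–D; rings B and C are joined by a biaryl bond ortho to their phenolic hydroxyls. Lactone 1 carries ring A on its C4–CH2 arm and ring B on its C3–CH2 arm, whereas lactone 2 carries ring C on C4–CH2 and ring D on C3–CH2. The biaryl therefore links a C3 arm of one lactone to a C4 arm of the other, and there is no symmetry to exploit. Each lactone has two adjacent stereocentres, the fully substituted carbinol carbon C3 and the methine C4, both R. Fragile groups are the four electron-rich phenols (the 2,2'-biphenol is easily oxidised), the tertiary α-hydroxy lactones (opened by base) and the p-oxygenated benzylic positions (easily ionised). The real difficulty is the quaternary C3 with its oxygen on the same face as the C4 substituent: an electrophile entering a C3 enolate should come anti to C4, so oxygen must already sit on C3 when the benzylic carbon arrives. This has to be achieved twice, on a biaryl whose two benzylic termini need opposite polarity. The key step exploits the pattern at lactone 1: C4 bears a benzylic carbon (to ring A) that can act as a carbanion, and C3 bears oxygen plus a benzylic carbon (to ring B) that can act as an electrophile. This is the pattern of a C3-oxygenated C3=C4 butenolide, with C5 available as a chiral acetal carbon.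

## Logic of the disconnections

**34 ⇐ 33.** The six O–CH2Ph bonds (four phenolic, two on the tertiary C3 oxygens) are cut last. One neutral hydrogenolysis then unveils all phenols and both carbinols at the very end. The demand is that all sulfur is gone beforehand and that every earlier step tolerates benzyl ethers.

**33 ⇐ 31.** At C5 of lactone 1 a C–H bond is replaced, in the retrosynthetic sense, by the C–O bond to the menthyl auxiliary, which raises C5 to an acyl acetal. This puts the controlling stereocentre next to C4. The forward step must open the acetal, reduce C5 and reclose the ring with the carbonyl still on C2, without harming lactone 2.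

**31 ⇐ 30.** The CH2 between ring A and C4 is traced back to a dithioketal carbon (two C–S bonds). This turns the ring A benzylic carbon into a donor. The forward demand is a desulfurisation that spares benzyl ethers and both lactones.

**30 ⇐ 18 + 8 + 27 (key).** The C4–C(benzylic, ring A) bond and the C3–CH2(ring B) bond are cut. This is the only cut that delivers both stereocentres of lactone 1 and both of its benzylic C–C bonds in one operation, with oxygen already on C3. The gain is three fragments of comparable size, one of which carries the finished lactone 2. The demands are 1,4-addition anti to the C5 alkoxy group, C-alkylation anti to the new C4 substituent, and an electrophile without acidic hydrogens.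

**27 ⇐ 26.** The C–Br bond is traced back to a C–O–Si bond. The labile p-alkoxybenzylic bromide is thus made in the last step before use. The forward conversion must not brominate the electron-rich rings.

**26 ⇐ 24 ⇐ 23.** The same two retro-operations as for lactone 1: C5–H back to the C5 acetal, and the ring C benzylic CH2 back to the dithioketal.

**23 ⇐ 16 + 8 + 20.** The C4–C(benzylic, ring C) and C3–CH2(ring D) bonds of lactone 2 are cut by the same transform. Both lactones then come from one enantiomer of one building block, which is why both are (3R,4R). This step also rehearses the key step on simple material. The demand is that the silyl-protected benzylic oxygen on ring B survives lithiation.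

**16 ⇐ 12 + 15.** The ring B–ring C bond is cut. The two rings need different benzylic functions (a dithiane donor and a masked electrophile), so cross-coupling two differentiated halves of one aldehyde avoids a statistical desymmetrisation. The demands are a coupling that tolerates the thioacetal and the absence of aryl bromide before any lithiation.

**12 ⇐ 10 + 11; 15 ⇐ 14 ⇐ 13 ⇐ 10; 10 ⇐ 9.** These are C–S, C–B, O–Si and O–benzyl bond formations and one carbonyl reduction on a single bromo aldehyde.

**8 ⇐ 7 ⇐ 6 ⇐ 5.** The C3–O bond is introduced by syn-dihydroxylation of C3=C4, and the double bond is restored by loss of the C4 oxygen. The demand is an elimination that leaves the C5 acetal centre untouched.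

**5 ⇐ 3 + 4; 3 ⇐ 1.** The acetal C5–O bond is cut, and the butenolide is traced back to a furan by oxidative loss of one carbon.

**18 ⇐ 17 + 11; 20 ⇐ 19.** One thioacetalisation and one bromination supply the ring A donor and the ring D electrophile.

## Other disconnections considered

**Alternative 1:** The cut is the C5–O1 bond of lactone 2. The ring is traced back to the prochiral cyclobutanone A2, and a Baeyer–Villiger monooxygenase with O2 and NADPH would insert oxygen into one of the two enantiotopic acyl–carbon bonds to give the (S)-lactone A1. A1 has the same spatial arrangement at C4 as the target; the descriptor differs only because C3 carries no oxygen yet.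

- In its favour: it is catalytic and reagent-controlled, uses air as oxidant, and needs no auxiliary, no dithiane and no nickel. On atom economy and waste it is better than the chosen plan.
- Against it here: it sets only C4 of lactone 2. C3 would still need two separate enolate operations (oxygen first, then the ring D benzyl group). The allyl group on ring B of A1 must still be built into the whole of lactone 1. The large, lipophilic biaryl A2 is far from the usual substrate size of such enzymes, so screening or engineering is likely.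
- Comparison: on structure, the chosen plan makes two C–C bonds and two stereocentres per operation, against one stereocentre and no skeletal C–C bond. On mechanism, the later C3 alkylation would rely on the same anti-to-C4 rule, so the two are equal in stereochemical predictability. On step economy, the alternative is clearly longer.

**Alternative 2:** The cut is the C2–C3 bond of both lactones. CH2=CHMgBr would add to both carbonyls of the bis(β-benzyloxy ketone) A4 under MgBr2·OEt2 chelation to give the bis(tertiary allylic alcohol) A3, with the vinyl groups as latent C2.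

- In its favour: both tertiary carbinols form in one two-directional operation. A six-membered chelate with attack anti to the α-benzyl group translates into the required hydroxyl-cis-to-C4-benzyl arrangement, so in stereochemical sense it is equal to the chosen plan. A final hydrogenolysis could free the primary alcohols and lactonise in the same pot, which is equal or better as an endgame.
- Against it here: A4 has an epimerisable α-centre, a β-benzyloxy group prone to elimination and a doubly activated benzylic α'-methylene, so enolisation by the basic Grignard reagent is a serious competitor. Control through an acyclic chelate is less rigid than the ring-based control of the chosen plan. A4 is unsymmetrical end to end, so its two α-stereocentres and two ketones must be built separately. The vinyl groups of A3 must later be cleaved oxidatively beside four electron-rich arenes.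
- Comparison: better in convergence at the carbinol-forming step, weaker in substrate stability and certainty of selectivity, and not shorter overall once the synthesis of A4 is counted.

**Alternative 3:** The cut is the C4–C5 bond of both lactones. CH2=CHMgBr with CuI would open both trisubstituted epoxy alcohols of A6 at their CH carbons with inversion to give the bis(1,2-diol) A5, with vinyl as latent C5 and CH2OH as latent C2.

- In its favour: both stereocentres of each lactone come from a catalytic Sharpless epoxidation followed by a stereospecific SN2 opening. The tertiary carbinol has the right configuration by construction. Attack at C3 of a 2,3-epoxy alcohol with a fully substituted C2 is the normal regiochemistry. In catalyst control and certainty of the C3 configuration it is better than the chosen plan.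
- Against it here: opening at a secondary carbon flanked by a benzyl group and a quaternary epoxide carbon should be slow, with Payne rearrangement, halohydrin formation and elimination as competitors. A6 presupposes two trisubstituted double bonds of defined geometry on an unsymmetrical biaryl. After the key step each arm of A5 still needs the primary alcohol oxidised to the acid without diol cleavage, the vinyl group degraded to CH2OH beside electron-rich arenes, and lactonisation.
- Comparison: equal in setting two stereocentres per lactone in two operations, better in independence from a stoichiometric auxiliary, clearly worse in step count after the key step and in the effort to reach A6.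

Key step: step 18

## Steps

Step 1
Reactants: 1 furfural
Product: 3 5-hydroxyfuran-2(5H)-one, via furfural endoperoxide 2 (not isolated)
Conditions: O2, hν (visible), methylene blue (cat.), MeOH, rt
Reagents that add atoms: dioxygen, O=O
Why: Sensitised photooxygenation: singlet oxygen adds [4+2] across the furan to give 2, and methanol cleaves off the formyl carbon as methyl formate, which leaves the hydroxybutenolide; this is a long-established preparation.

Step 2
Reactants: 3 5-hydroxyfuran-2(5H)-one; 4 (+)-menthol
Product: 5 (5S)-5-[(1S,2R,5S)-menthyloxy]furan-2(5H)-one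
Conditions: p-TsOH (cat.), toluene, reflux with azeotropic removal of water; crystallisation (hexane), mother liquor re-equilibrated with p-TsOH
Reagents that add atoms: none
Why: Acid-catalysed acetalisation of the pseudo-acid gives both C5 epimers; the (5S) epimer should crystallise, being the mirror image of the (5R) acetal of (−)-menthol whose crystallisation is well established, and acid epimerisation of the mother liquor funnels material into it (crystallisation-induced diastereomer enrichment).

Step 3
Reactants: 5 (5S)-5-[(1S,2R,5S)-menthyloxy]furan-2(5H)-one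
Product: 6 (3R,4S,5S)-3,4-dihydroxy-5-[(1S,2R,5S)-menthyloxy]dihydrofuran-2(3H)-one
Conditions: OsO4 (cat.), NMO, citric acid, t-BuOH/H2O, rt
Reagents that add atoms: N-methylmorpholine N-oxide, C[N+]1([O-])CCOCC1; water, O
Why: Catalytic syn-dihydroxylation of the electron-poor alkene, with citric acid to keep the catalyst turning over and the medium non-basic; attack anti to the menthyloxy group is expected, but both new centres are erased in step 5, so the face selectivity is not critical.

Step 4
Reactants: 6 (3R,4S,5S)-3,4-dihydroxy-5-[(1S,2R,5S)-menthyloxy]dihydrofuran-2(3H)-one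
Product: 7 (3R,4S,5S)-3,4-bis(benzyloxy)-5-[(1S,2R,5S)-menthyloxy]dihydrofuran-2(3H)-one
Conditions: BnBr, Ag2O, 4 Å MS, CH2Cl2/toluene, rt, dark
Reagents that add atoms: benzyl bromide, BrCc1ccccc1
Why: Ag2O-mediated Williamson benzylation is the standard non-basic way to etherify α-hydroxy lactones without enolisation or ring opening; any material that eliminates prematurely is already the product of step 5.

Step 5
Reactants: 7 (3R,4S,5S)-3,4-bis(benzyloxy)-5-[(1S,2R,5S)-menthyloxy]dihydrofuran-2(3H)-one
Product: 8 (5S)-3-(benzyloxy)-5-[(1S,2R,5S)-menthyloxy]furan-2(5H)-one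
Conditions: DBU, CH2Cl2, 0 °C
Reagents that add atoms: none
Why: E1cB β-elimination: only H3 is acidic and only the C4 benzyloxy group is β to the carbonyl, so benzyl alcohol is lost regiospecifically to give the 2-alkoxy enoate, as known for O-benzylated aldonolactones; low temperature and short contact are chosen to keep the C5 acetal centre intact.

Step 6
Reactants: 9 5-bromovanillin
Product: 10 4-(benzyloxy)-3-bromo-5-methoxybenzaldehyde
Conditions: BnBr, K2CO3, DMF, 60 °C
Reagents that add atoms: benzyl bromide, BrCc1ccccc1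
Why: Williamson etherification of the phenol; the aldehyde and the aryl bromide are inert.

Step 7
Reactants: 10 4-(benzyloxy)-3-bromo-5-methoxybenzaldehyde; 11 propane-1,3-dithiol
Product: 12 2-[4-(benzyloxy)-3-bromo-5-methoxyphenyl]-1,3-dithiane
Conditions: BF3·OEt2 (cat.), CH2Cl2, 0 °C → rt
Reagents that add atoms: none
Why: Lewis-acid-catalysed dithioacetalisation; it is done before any silyl ether exists, so the Lewis acid meets no sensitive group.

Step 8
Reactants: 10 4-(benzyloxy)-3-bromo-5-methoxybenzaldehyde
Product: 13 [4-(benzyloxy)-3-bromo-5-methoxyphenyl]methanol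
Conditions: NaBH4, MeOH/THF, 0 °C
Reagents that add atoms: none
Why: Borohydride reduction of the aldehyde; the aryl bromide and the benzyl ether are untouched.

Step 9
Reactants: 13 [4-(benzyloxy)-3-bromo-5-methoxyphenyl]methanol
Product: 14 {[4-(benzyloxy)-3-bromo-5-methoxybenzyl]oxy}(tert-butyl)dimethylsilane
Conditions: TBSCl, imidazole, DMF, rt
Reagents that add atoms: tert-butyldimethylsilyl chloride, CC(C)(C)[Si](C)(C)Cl
Why: Standard silylation of a primary alcohol; the silyl ether masks the future benzylic electrophile of ring B through organolithium, hydride and hydroxide steps.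

Step 10
Reactants: 14 {[4-(benzyloxy)-3-bromo-5-methoxybenzyl]oxy}(tert-butyl)dimethylsilane
Product: 15 2-[2-(benzyloxy)-5-({[tert-butyl(dimethyl)silyl]oxy}methyl)-3-methoxyphenyl]-4,4,5,5-tetramethyl-1,3,2-dioxaborolane
Conditions: B2pin2, Pd(dppf)Cl2 (cat.), KOAc, 1,4-dioxane, 90 °C
Reagents that add atoms: bis(pinacolato)diboron, CC1(C)OB(OC1(C)C)B1OC(C)(C)C(C)(C)O1
Why: Miyaura borylation of the aryl bromide; the weak base KOAc leaves the silyl and benzyl ethers alone.

Step 11
Reactants: 12 2-[4-(benzyloxy)-3-bromo-5-methoxyphenyl]-1,3-dithiane; 15 2-[2-(benzyloxy)-5-({[tert-butyl(dimethyl)silyl]oxy}methyl)-3-methoxyphenyl]-4,4,5,5-tetramethyl-1,3,2-dioxaborolane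
Product: 16 2-[2',6-bis(benzyloxy)-5'-({[tert-butyl(dimethyl)silyl]oxy}methyl)-3',5-dimethoxybiphenyl-3-yl]-1,3-dithiane
Conditions: Pd(OAc)2 (cat.), SPhos, K3PO4, toluene/H2O, 90 °C
Reagents that add atoms: none
Why: Suzuki–Miyaura coupling gives the 2,2'-dialkoxybiaryl with the two benzylic carbons already differentiated; a bulky biarylphosphine is chosen for the ortho-alkoxy partners and for tolerance of the thioacetal, and the bromine is consumed here so that none is left for the lithiation in step 14.

Step 12
Reactants: 17 4-(benzyloxy)-3-methoxybenzaldehyde; 11 propane-1,3-dithiol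
Product: 18 2-[4-(benzyloxy)-3-methoxyphenyl]-1,3-dithiane
Conditions: BF3·OEt2 (cat.), CH2Cl2, 0 °C → rt
Reagents that add atoms: none
Why: Lewis-acid-catalysed dithioacetalisation gives the ring A acyl-anion equivalent.

Step 13
Reactants: 19 [4-(benzyloxy)-3-methoxyphenyl]methanol
Product: 20 4-(benzyloxy)-3-methoxybenzyl bromide
Conditions: PBr3, Et2O, 0 °C; used at once
Reagents that add atoms: phosphorus tribromide, BrP(Br)Br
Why: Standard conversion of a benzylic alcohol into the bromide; the labile p-alkoxybenzyl bromide is made immediately before use.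

Step 14
Reactants: 16 2-[2',6-bis(benzyloxy)-5'-({[tert-butyl(dimethyl)silyl]oxy}methyl)-3',5-dimethoxybiphenyl-3-yl]-1,3-dithiane; 8 (5S)-3-(benzyloxy)-5-[(1S,2R,5S)-menthyloxy]furan-2(5H)-one; 20 4-(benzyloxy)-3-methoxybenzyl bromide
Product: 23 (3R,4S,5S)-3-(benzyloxy)-3-[4-(benzyloxy)-3-methoxybenzyl]-4-{2-[biphenylyl group of 16]-1,3-dithian-2-yl}-5-[(1S,2R,5S)-menthyloxy]dihydrofuran-2(3H)-one, via lithiated biaryl dithiane 21 (not isolated), via lithium lactone enolate 22 (not isolated)
Conditions: n-BuLi, THF, −78 → −20 °C; 8, −78 °C; then 20, DMPU, −78 → −20 °C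
Reagents that add atoms: none
Why: Proposed new method: the same tandem sequence as in step 18 with a simple electrophile: the soft dithiane carbanion 21 should add 1,4 to the 2-alkoxy enoate 8 anti to the C5 menthyloxy group, and the chelated lithium enolate 22 is benzylated by 20 anti to the dithianyl group, which sets C4 and the fully substituted C3 of lactone 2. The closest known reaction type is the tandem conjugate addition/enolate benzylation of lithiated aryl dithianes on 5-menthyloxyfuran-2(5H)-one, together with the alkylation of α-alkoxy lactone enolates; only the C3 oxygen on the acceptor is new. Run first and on simple material, it also serves as the rehearsal for step 18.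

Step 15
Reactants: 23 tandem adduct of step 14
Product: 24 (3R,4S,5S)-3-(benzyloxy)-3-[4-(benzyloxy)-3-methoxybenzyl]-4-{[2',6-bis(benzyloxy)-5'-({[tert-butyl(dimethyl)silyl]oxy}methyl)-3',5-dimethoxybiphenyl-3-yl]methyl}-5-[(1S,2R,5S)-menthyloxy]dihydrofuran-2(3H)-one
Conditions: NiCl2·6H2O, NaBH4, MeOH/THF, 0 °C
Reagents that add atoms: none
Why: Ni2B formed from NiCl2 and NaBH4 cleaves the benzylic C–S bonds of the dithioketal (reductive desulfurisation) without touching benzyl or silyl ethers; no stereocentre is involved, and any acetal reduced prematurely by borohydride converges on 26 in step 16.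

Step 16
Reactants: 24 desulfurised acetal lactone of step 15
Product: 26 (3R,4R)-3-(benzyloxy)-3-[4-(benzyloxy)-3-methoxybenzyl]-4-{[2',6-bis(benzyloxy)-5'-({[tert-butyl(dimethyl)silyl]oxy}methyl)-3',5-dimethoxybiphenyl-3-yl]methyl}dihydrofuran-2(3H)-one, via ring-opened potassium hydroxy carboxylate 25 (not isolated)
Conditions: NaBH4, KOH, MeOH/THF/H2O, 0 °C → rt; then cold dilute HCl to pH 3
Reagents that add atoms: potassium hydroxide, [K+].[OH-] (supplies one carboxyl oxygen of 25; the number of oxygen atoms in 26 is unchanged)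
Why: Hydroxide opens the acyl acetal at the lactone carbonyl, menthol leaves from the hemiacetal, and the unmasked C5 formyl group is reduced at once by borohydride to give 25; acidification recloses the ring with the carbonyl still on C2, the known way of turning 5-alkoxy lactones into lactones. C3 is quaternary and C4 is guarded by the immediate reduction; silyl ether lost on acidification is of no consequence, because step 17 converts alcohol and silyl ether alike.

Step 17
Reactants: 26 silyl-protected lactone 2 biaryl of step 16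
Product: 27 (3R,4R)-3-(benzyloxy)-3-[4-(benzyloxy)-3-methoxybenzyl]-4-{[2',6-bis(benzyloxy)-5'-(bromomethyl)-3',5-dimethoxybiphenyl-3-yl]methyl}dihydrofuran-2(3H)-one
Conditions: Ph3PBr2, CH2Cl2, 0 °C → rt; used at once
Reagents that add atoms: dibromotriphenylphosphorane, BrP(Br)(c1ccccc1)(c1ccccc1)c1ccccc1
Why: Ph3PBr2 converts tert-butyldimethylsilyl ethers (and free alcohols) directly into bromides through an alkoxyphosphonium bromide; the p-alkoxybenzylic position should react fast, no free Br2 is present to brominate the electron-rich rings, and the lactone and benzyl ethers are inert.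

Step 18
Reactants: 18 2-[4-(benzyloxy)-3-methoxyphenyl]-1,3-dithiane; 8 (5S)-3-(benzyloxy)-5-[(1S,2R,5S)-menthyloxy]furan-2(5H)-one; 27 ring B benzylic bromide carrying lactone 2
Product: 30 (3R,4S,5S)-3-(benzyloxy)-4-{2-[4-(benzyloxy)-3-methoxyphenyl]-1,3-dithian-2-yl}-5-[(1S,2R,5S)-menthyloxy]-3-{[ring B of 27]methyl}dihydrofuran-2(3H)-one carrying the unchanged (3R,4R) lactone 2, via lithiated dithiane 28 (not isolated), via lithium lactone enolate 29 (not isolated)
Conditions: 18 (1.3 equiv), n-BuLi (1.25 equiv), THF, −78 → −20 °C; 8 (1.3 equiv), −78 °C; then 27 (1.0 equiv), DMPU, −78 → −20 °C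
Reagents that add atoms: none
Why: Proposed new method: n-BuLi removes the C2 proton of 18 to give the sulfur-stabilised, soft carbanion 28, which should add 1,4 to the 2-alkoxy enoate 8 at C4 on the face opposite the C5 menthyloxy group and so generate the lithium enolate 29, in which lithium can bridge the enolate oxygen and the C3 benzyloxy oxygen. 29 is then C-alkylated in an SN2 reaction by the p-alkoxybenzylic bromide 27 on the face opposite the very bulky dithianyl group at C4, which creates the C3–CH2 bond and the fully substituted C3 of 30. The closest known reaction type is the tandem conjugate addition of lithiated 2-aryl-1,3-dithianes to 5-menthyloxyfuran-2(5H)-one with in situ enolate benzylation, combined with the well-known alkylation of α-alkoxy lactone enolates to tertiary ethers; new is only the oxygen substituent on the acceptor carbon C3. No ring is closed. C4 is controlled by the (5S) acetal centre (addition trans to the alkoxy group) and C3 by the new C4 centre (alkylation trans to it), so carbon enters trans and the benzyloxy group ends cis to the C4 substituent, as the target requires. The step needs 1,4-addition over 1,2-addition and over deprotonation at C5, which the soft, hindered dithiane anion at −78 °C should secure even though the α-alkoxy group makes C4 less electrophilic. It needs C- over O-alkylation and no attack on lactone 2, which the lithium counter-ion, the high SN2 reactivity of 27 and the absence of any α-hydrogen in lactone 2 should secure. 28 is consumed by 8 before 27 is added and 27 is the limiting component, so neither the carbanion nor excess base meets the lactone of 27.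

Step 19
Reactants: 30 tandem adduct of step 18
Product: 31 (3R,4S,5S)-3-(benzyloxy)-4-[4-(benzyloxy)-3-methoxybenzyl]-5-[(1S,2R,5S)-menthyloxy]-3-{[ring B of 27]methyl}dihydrofuran-2(3H)-one carrying the unchanged (3R,4R) lactone 2
Conditions: NiCl2·6H2O, NaBH4, MeOH/THF, 0 °C, short contact
Reagents that add atoms: none
Why: Reductive desulfurisation of the benzylic dithioketal by Ni2B, as in step 15; the short time at 0 °C is meant to keep borohydride away from lactone 2, whose carbonyl is also shielded by its quaternary α-carbon.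

Step 20
Reactants: 31 desulfurised acetal lactone of step 19
Product: 33 hexa-O-benzyl ether of the target, via ring-opened dipotassium bis(hydroxy carboxylate) 32 (not isolated)
Conditions: NaBH4, KOH, MeOH/THF/H2O, 0 °C → rt; then dilute HCl to pH 2, rt
Reagents that add atoms: potassium hydroxide, [K+].[OH-] (supplies carboxyl oxygen of 32; the number of oxygen atoms in 33 is unchanged)
Why: As in step 16, hydroxide opens the menthyl acyl acetal and the freed C5 formyl group is reduced at once; lactone 2 is expected to be saponified in the same medium to its carboxylate, which shields it from hydride, so that 32 carries two γ-hydroxy carboxylates. Acidification recloses both rings; both C3 centres are quaternary and neither C4 is enolisable once C5 is reduced.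

Step 21
Reactants: 33 hexa-O-benzyl ether of the target
Product: 34 target, (3R,4R)-3-hydroxy-4-(4-hydroxy-3-methoxybenzyl)-3-{[2',6-dihydroxy-5'-{[(3R,4R)-4-hydroxy-4-(4-hydroxy-3-methoxybenzyl)-5-oxotetrahydrofuran-3-yl]methyl}-3',5-dimethoxybiphenyl-3-yl]methyl}dihydrofuran-2(3H)-one
Conditions: H2 (1 atm), Pd(OH)2/C, THF/MeOH, rt
Reagents that add atoms: none
Why: Hydrogenolysis cleaves the four aryl benzyl ethers and the two tertiary benzyl ethers in one neutral step; the benzylic C–C bonds, the lactones and all stereocentres are unaffected, and sulfur was removed two steps earlier.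

## Compound list

1 | furfural (furan-2-carbaldehyde) | O=Cc1ccco1 | starting material
2 | 2,3,7-trioxabicyclo[2.2.1]hept-5-ene-1-carbaldehyde (furfural endoperoxide, formed in the flask) | O=CC12C=CC(OO1)O2 | intermediate
3 | 5-hydroxyfuran-2(5H)-one | O=C1OC(O)C=C1 | intermediate
4 | (+)-menthol, (1S,2R,5S)-2-isopropyl-5-methylcyclohexan-1-ol | CC(C)[C@H]1CC[C@H](C)C[C@@H]1O | starting material
5 | (5S)-5-[(1S,2R,5S)-menthyloxy]furan-2(5H)-one | O=C1O[C@H](O[C@H]2C[C@@H](C)CC[C@@H]2C(C)C)C=C1 | intermediate
6 | (3R,4S,5S)-3,4-dihydroxy-5-[(1S,2R,5S)-menthyloxy]dihydrofuran-2(3H)-one (cis-diol anti to the menthyloxy group) | O=C1O[C@H](O[C@H]2C[C@@H](C)CC[C@@H]2C(C)C)[C@@H](O)[C@H]1O | intermediate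
7 | (3R,4S,5S)-3,4-bis(benzyloxy)-5-[(1S,2R,5S)-menthyloxy]dihydrofuran-2(3H)-one | O=C1O[C@H](O[C@H]2C[C@@H](C)CC[C@@H]2C(C)C)[C@@H](OCc2ccccc2)[C@H]1OCc1ccccc1 | intermediate
8 | (5S)-3-(benzyloxy)-5-[(1S,2R,5S)-menthyloxy]furan-2(5H)-one | O=C1O[C@H](O[C@H]2C[C@@H](C)CC[C@@H]2C(C)C)C=C1OCc1ccccc1 | intermediate
9 | 5-bromovanillin (3-bromo-4-hydroxy-5-methoxybenzaldehyde) | COc1cc(C=O)cc(Br)c1O | starting material
10 | 4-(benzyloxy)-3-bromo-5-methoxybenzaldehyde | COc1cc(C=O)cc(Br)c1OCc1ccccc1 | intermediate
11 | propane-1,3-dithiol | SCCCS | starting material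
12 | 2-[4-(benzyloxy)-3-bromo-5-methoxyphenyl]-1,3-dithiane | COc1cc(cc(Br)c1OCc1ccccc1)C1SCCCS1 | intermediate
13 | [4-(benzyloxy)-3-bromo-5-methoxyphenyl]methanol | COc1cc(CO)cc(Br)c1OCc1ccccc1 | intermediate
14 | {[4-(benzyloxy)-3-bromo-5-methoxybenzyl]oxy}(tert-butyl)dimethylsilane | COc1cc(CO[Si](C)(C)C(C)(C)C)cc(Br)c1OCc1ccccc1 | intermediate
15 | 2-[2-(benzyloxy)-5-({[tert-butyl(dimethyl)silyl]oxy}methyl)-3-methoxyphenyl]-4,4,5,5-tetramethyl-1,3,2-dioxaborolane | COc1cc(CO[Si](C)(C)C(C)(C)C)cc(B2OC(C)(C)C(C)(C)O2)c1OCc1ccccc1 | intermediate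
16 | 2-[2',6-bis(benzyloxy)-5'-({[tert-butyl(dimethyl)silyl]oxy}methyl)-3',5-dimethoxybiphenyl-3-yl]-1,3-dithiane (unprimed ring = ring C, primed ring = ring B) | CC(C)(C)[Si](C)(C)OCc1cc(OC)c(OCc2ccccc2)c(c1)-c1cc(cc(OC)c1OCc1ccccc1)C1SCCCS1 | intermediate
17 | 4-(benzyloxy)-3-methoxybenzaldehyde | COc1cc(C=O)ccc1OCc1ccccc1 | starting material
18 | 2-[4-(benzyloxy)-3-methoxyphenyl]-1,3-dithiane | COc1cc(ccc1OCc1ccccc1)C1SCCCS1 | intermediate
19 | [4-(benzyloxy)-3-methoxyphenyl]methanol | COc1cc(CO)ccc1OCc1ccccc1 | starting material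
20 | 4-(benzyloxy)-3-methoxybenzyl bromide | COc1cc(CBr)ccc1OCc1ccccc1 | intermediate
21 | 2-lithio derivative of 16 (lithium on C2 of the dithiane; formed in the flask) | CC(C)(C)[Si](C)(C)OCc1cc(OC)c(OCc2ccccc2)c(c1)-c1cc(cc(OC)c1OCc1ccccc1)C1([Li])SCCCS1 | intermediate
22 | lithium (4S,5S)-3-(benzyloxy)-4-{2-[biphenylyl group of 16]-1,3-dithian-2-yl}-5-[(1S,2R,5S)-menthyloxy]-4,5-dihydrofuran-2-olate (formed in the flask) | CC(C)(C)[Si](C)(C)OCc1cc(OC)c(OCc2ccccc2)c(c1)-c1cc(cc(OC)c1OCc1ccccc1)C1(SCCCS1)[C@@H]1[C@@H](O[C@H]2C[C@@H](C)CC[C@@H]2C(C)C)OC(O[Li])=C1OCc1ccccc1 | intermediate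
23 | (3R,4S,5S)-3-(benzyloxy)-3-[4-(benzyloxy)-3-methoxybenzyl]-4-{2-[2',6-bis(benzyloxy)-5'-({[tert-butyl(dimethyl)silyl]oxy}methyl)-3',5-dimethoxybiphenyl-3-yl]-1,3-dithian-2-yl}-5-[(1S,2R,5S)-menthyloxy]dihydrofuran-2(3H)-one | CC(C)(C)[Si](C)(C)OCc1cc(OC)c(OCc2ccccc2)c(c1)-c1cc(cc(OC)c1OCc1ccccc1)C1(SCCCS1)[C@@H]1[C@@H](O[C@H]2C[C@@H](C)CC[C@@H]2C(C)C)OC(=O)[C@@]1(OCc1ccccc1)Cc1ccc(OCc2ccccc2)c(OC)c1 | intermediate
24 | (3R,4S,5S)-3-(benzyloxy)-3-[4-(benzyloxy)-3-methoxybenzyl]-4-{[2',6-bis(benzyloxy)-5'-({[tert-butyl(dimethyl)silyl]oxy}methyl)-3',5-dimethoxybiphenyl-3-yl]methyl}-5-[(1S,2R,5S)-menthyloxy]dihydrofuran-2(3H)-one | CC(C)(C)[Si](C)(C)OCc1cc(OC)c(OCc2ccccc2)c(c1)-c1cc(cc(OC)c1OCc1ccccc1)C[C@@H]1[C@@H](O[C@H]2C[C@@H](C)CC[C@@H]2C(C)C)OC(=O)[C@@]1(OCc1ccccc1)Cc1ccc(OCc2ccccc2)c(OC)c1 | intermediate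
25 | potassium (2R,3R)-2-(benzyloxy)-2-[4-(benzyloxy)-3-methoxybenzyl]-4-[biphenylyl group of 16 without dithiane]-3-(hydroxymethyl)butanoate (formed in the flask) | CC(C)(C)[Si](C)(C)OCc1cc(OC)c(OCc2ccccc2)c(c1)-c1cc(cc(OC)c1OCc1ccccc1)C[C@H](CO)[C@](OCc1ccccc1)(Cc1ccc(OCc2ccccc2)c(OC)c1)C(=O)[O-].[K+] | intermediate
26 | (3R,4R)-3-(benzyloxy)-3-[4-(benzyloxy)-3-methoxybenzyl]-4-{[2',6-bis(benzyloxy)-5'-({[tert-butyl(dimethyl)silyl]oxy}methyl)-3',5-dimethoxybiphenyl-3-yl]methyl}dihydrofuran-2(3H)-one | CC(C)(C)[Si](C)(C)OCc1cc(OC)c(OCc2ccccc2)c(c1)-c1cc(C[C@@H]2COC(=O)[C@@]2(OCc2ccccc2)Cc2ccc(OCc3ccccc3)c(OC)c2)cc(OC)c1OCc1ccccc1 | intermediate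
27 | (3R,4R)-3-(benzyloxy)-3-[4-(benzyloxy)-3-methoxybenzyl]-4-{[2',6-bis(benzyloxy)-5'-(bromomethyl)-3',5-dimethoxybiphenyl-3-yl]methyl}dihydrofuran-2(3H)-one | BrCc1cc(OC)c(OCc2ccccc2)c(c1)-c1cc(C[C@@H]2COC(=O)[C@@]2(OCc2ccccc2)Cc2ccc(OCc3ccccc3)c(OC)c2)cc(OC)c1OCc1ccccc1 | intermediate
28 | 2-lithio-2-[4-(benzyloxy)-3-methoxyphenyl]-1,3-dithiane (formed in the flask) | COc1cc(ccc1OCc1ccccc1)C1([Li])SCCCS1 | intermediate
29 | lithium (4S,5S)-3-(benzyloxy)-4-{2-[4-(benzyloxy)-3-methoxyphenyl]-1,3-dithian-2-yl}-5-[(1S,2R,5S)-menthyloxy]-4,5-dihydrofuran-2-olate (formed in the flask) | COc1cc(ccc1OCc1ccccc1)C1(SCCCS1)[C@@H]1[C@@H](O[C@H]2C[C@@H](C)CC[C@@H]2C(C)C)OC(O[Li])=C1OCc1ccccc1 | intermediate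
30 | (3R,4S,5S)-3-(benzyloxy)-4-{2-[4-(benzyloxy)-3-methoxyphenyl]-1,3-dithian-2-yl}-5-[(1S,2R,5S)-menthyloxy]-3-{[2',6-bis(benzyloxy)-3',5-dimethoxy-5'-{[(3R,4R)-4-(benzyloxy)-4-[4-(benzyloxy)-3-methoxybenzyl]-5-oxotetrahydrofuran-3-yl]methyl}biphenyl-3-yl]methyl}dihydrofuran-2(3H)-one (unprimed ring = ring B, primed ring = ring C) | COc1cc(ccc1OCc1ccccc1)C1(SCCCS1)[C@@H]1[C@@H](O[C@H]2C[C@@H](C)CC[C@@H]2C(C)C)OC(=O)[C@@]1(OCc1ccccc1)Cc1cc(OC)c(OCc2ccccc2)c(c1)-c1cc(C[C@@H]2COC(=O)[C@@]2(OCc2ccccc2)Cc2ccc(OCc3ccccc3)c(OC)c2)cc(OC)c1OCc1ccccc1 | intermediate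
31 | (3R,4S,5S)-3-(benzyloxy)-4-[4-(benzyloxy)-3-methoxybenzyl]-5-[(1S,2R,5S)-menthyloxy]-3-{[2',6-bis(benzyloxy)-3',5-dimethoxy-5'-{[(3R,4R)-4-(benzyloxy)-4-[4-(benzyloxy)-3-methoxybenzyl]-5-oxotetrahydrofuran-3-yl]methyl}biphenyl-3-yl]methyl}dihydrofuran-2(3H)-one | COc1cc(ccc1OCc1ccccc1)C[C@@H]1[C@@H](O[C@H]2C[C@@H](C)CC[C@@H]2C(C)C)OC(=O)[C@@]1(OCc1ccccc1)Cc1cc(OC)c(OCc2ccccc2)c(c1)-c1cc(C[C@@H]2COC(=O)[C@@]2(OCc2ccccc2)Cc2ccc(OCc3ccccc3)c(OC)c2)cc(OC)c1OCc1ccccc1 | intermediate
32 | dipotassium salt of the bis(γ-hydroxy acid) from 31: both lactones opened, C5 of lactone 1 reduced to CH2OH, both arms (2R,3R) (formed in the flask) | COc1cc(ccc1OCc1ccccc1)C[C@H](CO)[C@@](OCc1ccccc1)(C(=O)[O-])Cc1cc(OC)c(OCc2ccccc2)c(c1)-c1cc(C[C@H](CO)[C@](OCc2ccccc2)(Cc2ccc(OCc3ccccc3)c(OC)c2)C(=O)[O-])cc(OC)c1OCc1ccccc1.[K+].[K+] | intermediate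
33 | (3R,4R)-3-(benzyloxy)-4-[4-(benzyloxy)-3-methoxybenzyl]-3-{[2',6-bis(benzyloxy)-3',5-dimethoxy-5'-{[(3R,4R)-4-(benzyloxy)-4-[4-(benzyloxy)-3-methoxybenzyl]-5-oxotetrahydrofuran-3-yl]methyl}biphenyl-3-yl]methyl}dihydrofuran-2(3H)-one (hexa-O-benzyl ether of the target) | COc1cc(C[C@@H]2COC(=O)[C@@]2(OCc2ccccc2)Cc2cc(OC)c(OCc3ccccc3)c(c2)-c2cc(C[C@@H]3COC(=O)[C@@]3(OCc3ccccc3)Cc3ccc(OCc4ccccc4)c(OC)c3)cc(OC)c2OCc2ccccc2)ccc1OCc1ccccc1 | intermediate
34 | (3R,4R)-3-hydroxy-4-(4-hydroxy-3-methoxybenzyl)-3-{[2',6-dihydroxy-5'-{[(3R,4R)-4-hydroxy-4-(4-hydroxy-3-methoxybenzyl)-5-oxotetrahydrofuran-3-yl]methyl}-3',5-dimethoxybiphenyl-3-yl]methyl}dihydrofuran-2(3H)-one | COc1cc(C[C@@H]2COC(=O)[C@@]2(O)Cc2cc(OC)c(O)c(-c3cc(C[C@@H]4COC(=O)[C@@]4(O)Cc4ccc(O)c(OC)c4)cc(OC)c3O)c2)ccc1O | target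

## Step count and least certain steps

Total: 21 steps. Longest linear sequence: 13 steps (from 9 through steps 6, 8, 9, 10, 11 and 14–21; the line from 1 through steps 1–5 and 14–21 is equally long).

**Step 18 (key step, proposed new method).** The most likely failure is a sluggish conjugate addition to the α-alkoxy enoate, so that 28 instead removes the acetal proton at C5 or adds to the carbonyl. The second risk is slow C-alkylation of the crowded, fully substituted enolate, which leaves time for reversal of the addition or for O-alkylation.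

The fallback uses only known reaction types. It sets out from 18 and 5 and rejoins the route at 31, so step 19 falls away.
- 28 is added to the unsubstituted acceptor 5 and the enolate is protonated (the established conjugate addition). This gives (4S,5S)-4-{2-[4-(benzyloxy)-3-methoxyphenyl]-1,3-dithian-2-yl}-5-[(1S,2R,5S)-menthyloxy]dihydrofuran-2(3H)-one F1.
- NiCl2·6H2O/NaBH4 removes the sulfur to give (4S,5S)-4-[4-(benzyloxy)-3-methoxybenzyl]-5-[(1S,2R,5S)-menthyloxy]dihydrofuran-2(3H)-one F2.
- The potassium enolate of F2 (KN(SiMe3)2, THF, −78 °C) is hydroxylated with 2-(phenylsulfonyl)-3-phenyloxaziridine to the (3S,4S,5S)-3-hydroxy lactone F3. Oxygen is expected anti to the C4 benzyl group, but this centre is made planar again later.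
- BnBr/Ag2O gives the (3S,4S,5S)-3-benzyloxy lactone F4.
- LiN(iPr)2 (THF/DMPU, −78 °C) regenerates the C3 enolate, which is benzylated by 27 anti to the C4 substituent to give 31.

Oxygen is still on C3 before carbon arrives, so the stereochemical logic is unchanged. The price is three more steps.

**Step 14 (proposed new method).** The process risks are the same. Because 20 is a small, very reactive electrophile, a failure here would lie in the addition stage: competing deprotonation at C5 or carbonyl addition by 21.

The fallback with known chemistry sets out from 16 and 5 and rejoins the route at 24.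
- 21 is added to 5 with protonation to give the (4S,5S) adduct of the biaryl dithiane F5.
- NiCl2·6H2O/NaBH4 gives the (4S,5S)-4-(biarylmethyl)-5-menthyloxy lactone F6.
- KN(SiMe3)2 and 2-(phenylsulfonyl)-3-phenyloxaziridine give the (3S,4S,5S)-3-hydroxy lactone F7.
- BnBr/Ag2O gives the (3S,4S,5S)-3-benzyloxy lactone F8.
- LiN(iPr)2 followed by 20 gives 24 by alkylation anti to the C4 substituent.

**Step 20.** The most likely failure is loss of configuration at C4 by enolisation of the transient C5 aldehyde in strong base. Partial hydride reduction of lactone 2 before it is saponified is the second risk. The fallback sets out from 31 and rejoins the route at 33. Aqueous CF3CO2H in THF hydrolyses the menthyl acetal to the 5-hydroxy lactone F9 (a mixture at C5). NaBH4 in THF/MeOH at −20 °C reduces its open-chain formyl tautomer, and acidification gives 33. No hydroxide is used, so the aldehyde never meets strong base and lactone 2 is never opened.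

**Step 5.** The most likely failure is epimerisation at C5: the amidine base can remove the γ-proton of the product to give a 2-oxyfuran-type anion. Incomplete elimination is the second risk. The fallback sets out from 6 and rejoins the route at 8.
- Ac2O/pyridine gives the (3R,4S,5S)-3,4-diacetate F10.
- Et3N in CH2Cl2 at 0 °C eliminates acetic acid to give the 3-acetoxy butenolide F11. Acetate is a far better leaving group than benzyl alkoxide, so a much weaker base suffices; this is the well-known behaviour of acylated aldonolactones.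
- Hydrazine acetate in DMF at 0 °C cleaves the enol ester to the 3-hydroxy butenolide F12.
- BnBr/Ag2O benzylates the enol oxygen to give 8.

**Step 11.** The most likely failure is inhibition of the palladium catalyst by the dithiane sulfur atoms, together with protodeboronation of the electron-rich ortho-alkoxy boronate. The fallback sets out from 10 and 15 and rejoins the route at 16. The aldehyde 10 is coupled with 15 under the same Suzuki–Miyaura conditions, now without sulfur, to give 2',6-bis(benzyloxy)-5'-({[tert-butyl(dimethyl)silyl]oxy}methyl)-3',5-dimethoxybiphenyl-3-carbaldehyde F13. F13 is then thioacetalised with 11 under the mild Lewis acid MgBr2·OEt2 (Et2O, rt) to give 16. Should the silyl ether suffer, TBSCl/imidazole restores it.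

## Further compounds

F1 | step 18 | (4S,5S)-4-{2-[4-(benzyloxy)-3-methoxyphenyl]-1,3-dithian-2-yl}-5-[(1S,2R,5S)-menthyloxy]dihydrofuran-2(3H)-one | COc1cc(ccc1OCc1ccccc1)C1(SCCCS1)[C@@H]1[C@@H](O[C@H]2C[C@@H](C)CC[C@@H]2C(C)C)OC(=O)C1
F2 | step 18 | (4S,5S)-4-[4-(benzyloxy)-3-methoxybenzyl]-5-[(1S,2R,5S)-menthyloxy]dihydrofuran-2(3H)-one | COc1cc(ccc1OCc1ccccc1)C[C@@H]1[C@@H](O[C@H]2C[C@@H](C)CC[C@@H]2C(C)C)OC(=O)C1
F3 | step 18 | (3S,4S,5S)-4-[4-(benzyloxy)-3-methoxybenzyl]-3-hydroxy-5-[(1S,2R,5S)-menthyloxy]dihydrofuran-2(3H)-one | COc1cc(ccc1OCc1ccccc1)C[C@@H]1[C@@H](O[C@H]2C[C@@H](C)CC[C@@H]2C(C)C)OC(=O)[C@H]1O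
F4 | step 18 | (3S,4S,5S)-3-(benzyloxy)-4-[4-(benzyloxy)-3-methoxybenzyl]-5-[(1S,2R,5S)-menthyloxy]dihydrofuran-2(3H)-one | COc1cc(ccc1OCc1ccccc1)C[C@@H]1[C@@H](O[C@H]2C[C@@H](C)CC[C@@H]2C(C)C)OC(=O)[C@H]1OCc1ccccc1
F5 | step 14 | (4S,5S)-4-{2-[2',6-bis(benzyloxy)-5'-({[tert-butyl(dimethyl)silyl]oxy}methyl)-3',5-dimethoxybiphenyl-3-yl]-1,3-dithian-2-yl}-5-[(1S,2R,5S)-menthyloxy]dihydrofuran-2(3H)-one | CC(C)(C)[Si](C)(C)OCc1cc(OC)c(OCc2ccccc2)c(c1)-c1cc(cc(OC)c1OCc1ccccc1)C1(SCCCS1)[C@@H]1[C@@H](O[C@H]2C[C@@H](C)CC[C@@H]2C(C)C)OC(=O)C1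
F6 | step 14 | (4S,5S)-4-{[2',6-bis(benzyloxy)-5'-({[tert-butyl(dimethyl)silyl]oxy}methyl)-3',5-dimethoxybiphenyl-3-yl]methyl}-5-[(1S,2R,5S)-menthyloxy]dihydrofuran-2(3H)-one | CC(C)(C)[Si](C)(C)OCc1cc(OC)c(OCc2ccccc2)c(c1)-c1cc(cc(OC)c1OCc1ccccc1)C[C@@H]1[C@@H](O[C@H]2C[C@@H](C)CC[C@@H]2C(C)C)OC(=O)C1
F7 | step 14 | (3S,4S,5S)-3-hydroxy derivative of F6 | CC(C)(C)[Si](C)(C)OCc1cc(OC)c(OCc2ccccc2)c(c1)-c1cc(cc(OC)c1OCc1ccccc1)C[C@@H]1[C@@H](O[C@H]2C[C@@H](C)CC[C@@H]2C(C)C)OC(=O)[C@H]1O
F8 | step 14 | (3S,4S,5S)-3-benzyloxy derivative of F6 | CC(C)(C)[Si](C)(C)OCc1cc(OC)c(OCc2ccccc2)c(c1)-c1cc(cc(OC)c1OCc1ccccc1)C[C@@H]1[C@@H](O[C@H]2C[C@@H](C)CC[C@@H]2C(C)C)OC(=O)[C@H]1OCc1ccccc1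
F9 | step 20 | 5-hydroxy lactone (lactol, both C5 epimers) from 31 by loss of menthol; lactone 1 (3R,4S), lactone 2 (3R,4R) | COc1cc(ccc1OCc1ccccc1)C[C@@H]1C(O)OC(=O)[C@@]1(OCc1ccccc1)Cc1cc(OC)c(OCc2ccccc2)c(c1)-c1cc(C[C@@H]2COC(=O)[C@@]2(OCc2ccccc2)Cc2ccc(OCc3ccccc3)c(OC)c2)cc(OC)c1OCc1ccccc1
F10 | step 5 | (3R,4S,5S)-3,4-diacetoxy-5-[(1S,2R,5S)-menthyloxy]dihydrofuran-2(3H)-one | O=C1O[C@H](O[C@H]2C[C@@H](C)CC[C@@H]2C(C)C)[C@@H](OC(C)=O)[C@H]1OC(C)=O
F11 | step 5 | (5S)-3-acetoxy-5-[(1S,2R,5S)-menthyloxy]furan-2(5H)-one | O=C1O[C@H](O[C@H]2C[C@@H](C)CC[C@@H]2C(C)C)C=C1OC(C)=O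
F12 | step 5 | (5S)-3-hydroxy-5-[(1S,2R,5S)-menthyloxy]furan-2(5H)-one | O=C1O[C@H](O[C@H]2C[C@@H](C)CC[C@@H]2C(C)C)C=C1O
F13 | step 11 | 2',6-bis(benzyloxy)-5'-({[tert-butyl(dimethyl)silyl]oxy}methyl)-3',5-dimethoxybiphenyl-3-carbaldehyde | CC(C)(C)[Si](C)(C)OCc1cc(OC)c(OCc2ccccc2)c(c1)-c1cc(C=O)cc(OC)c1OCc1ccccc1
A1 | alternative 1 | (S)-4-{[5'-allyl-2',6-bis(benzyloxy)-3',5-dimethoxybiphenyl-3-yl]methyl}dihydrofuran-2(3H)-one | C=CCc1cc(OC)c(OCc2ccccc2)c(c1)-c1cc(C[C@@H]2COC(=O)C2)cc(OC)c1OCc1ccccc1
A2 | alternative 1 | 3-{[5'-allyl-2',6-bis(benzyloxy)-3',5-dimethoxybiphenyl-3-yl]methyl}cyclobutan-1-one | C=CCc1cc(OC)c(OCc2ccccc2)c(c1)-c1cc(CC2CC(=O)C2)cc(OC)c1OCc1ccccc1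
A3 | alternative 2 | bis(tertiary allylic alcohol): each arm ArCH2–CH(CH2OBn)–C(OH)(CH=CH2)–CH2Ar' on the hexabenzylated biaryl skeleton, vinyl groups as latent C2 | COc1cc(C[C@H](COCc2ccccc2)[C@@](O)(C=C)Cc2cc(OC)c(OCc3ccccc3)c(c2)-c2cc(C[C@H](COCc3ccccc3)[C@@](O)(C=C)Cc3ccc(OCc4ccccc4)c(OC)c3)cc(OC)c2OCc2ccccc2)ccc1OCc1ccccc1
A4 | alternative 2 | bis(β-benzyloxy ketone): each arm ArCH2–CH(CH2OBn)–C(=O)–CH2Ar', both α-centres R | COc1cc(C[C@H](COCc2ccccc2)C(=O)Cc2cc(OC)c(OCc3ccccc3)c(c2)-c2cc(C[C@H](COCc3ccccc3)C(=O)Cc3ccc(OCc4ccccc4)c(OC)c3)cc(OC)c2OCc2ccccc2)ccc1OCc1ccccc1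
A5 | alternative 3 | bis(1,2-diol): each arm ArCH2–CH(CH=CH2)–C(OH)(CH2OH)–CH2Ar', vinyl groups as latent C5, CH2OH groups as latent C2 | COc1cc(C[C@H](C=C)[C@@](O)(CO)Cc2cc(OC)c(OCc3ccccc3)c(c2)-c2cc(C[C@H](C=C)[C@@](O)(CO)Cc3ccc(OCc4ccccc4)c(OC)c3)cc(OC)c2OCc2ccccc2)ccc1OCc1ccccc1
A6 | alternative 3 | bis(2,3-epoxy alcohol): each arm a (2S,3R)-2-(arylmethyl)-3-(arylmethyl)oxiran-2-yl methanol | COc1cc(C[C@H]2O[C@]2(CO)Cc2cc(OC)c(OCc3ccccc3)c(c2)-c2cc(C[C@H]3O[C@]3(CO)Cc3ccc(OCc4ccccc4)c(OC)c3)cc(OC)c2OCc2ccccc2)ccc1OCc1ccccc1
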